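**Retrosynthetic overview**
1. Target ⇐ desilylation ⇐ crossed Claisen-type C-acylation of a bicyclo[3.2.1]octane-2,4,8-trione with (R)-2-methylbutanoic acid (made by Evans alkylation).
2. Trione ⇐ bicyclic 2,8-dione (enone formation, β-oxygenation, oxidation) ⇐ intramolecular Michael addition of a 5-prenylcyclopentanone enolate onto a vinyl ketone on the neighbouring quaternary carbon; the vinyl ketone comes from an intermolecular Mannich reaction of an acetyl group.
3. Quaternary carbon and its neighbour ⇐ three-component coupling on (S)-4-silyloxy-2-methylcyclopentenone: conjugate addition of isopropenyl anti to OTBS, then intermolecular aldol with acetaldehyde (the key fragment-joining C–C bond). OTBS is then removed by elimination and hydrogenation; isopropenyl becomes the tertiary alcohol by Mukaiyama hydration.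
4. Ring order: five-membered ring first (Piancatelli rearrangement, lipase resolution), six-membered ring second (Michael closure), which forces the bridgeheads cis and leaves the hydroxypropyl group exo.

Assumption: the carbinol carbon of the 1-hydroxyethyl group (9–16) and the prenyl-bearing ring carbon (15–22) are carried as epimer mixtures and drawn without configuration, because both centres are erased in steps 12 and 15.

**Route**

Step 1
Reactants: 1 1-(furan-2-yl)ethanol (racemic)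
Product: 2 rac-trans-4-hydroxy-5-methylcyclopent-2-en-1-one
Conditions: ZnCl2, 1,4-dioxane/H2O, reflux
Reagents that add atoms: water O
Why: Piancatelli rearrangement (loss of water, water addition at C-5 of the furan, ring opening, conrotatory 4π electrocyclisation) gives the trans hydroxy enone as a racemate.

Step 2
Reactants: 2 rac-trans-4-hydroxy-5-methylcyclopent-2-en-1-one
Product: 3 rac-4-hydroxy-2-methylcyclopent-2-en-1-one
Conditions: aq. phosphate buffer (pH 8), 1,4-dioxane, 50 °C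
Reagents that add atoms: water O
Why: Base-mediated enone transposition (conjugate addition of water, then E1cB loss of the original hydroxyl through the C-5 enolate) gives the thermodynamically preferred 2-methyl enone.

Step 3
Reactants: 3 rac-4-hydroxy-2-methylcyclopent-2-en-1-one
Product: 4 (S)-4-hydroxy-2-methylcyclopent-2-en-1-one
Conditions: immobilised Candida antarctica lipase B, vinyl acetate (0.6 equiv), MTBE, rt, to about 55% conversion
Reagents that add atoms: none
Why: Lipase-catalysed kinetic resolution by enantioselective transesterification acetylates the (R)-alcohol and leaves the (S)-alcohol, whose stereocentre steers step 5, in high ee.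

Step 4
Reactants: 4 (S)-4-hydroxy-2-methylcyclopent-2-en-1-one
Product: 5 (S)-4-[(tert-butyldimethylsilyl)oxy]-2-methylcyclopent-2-en-1-one
Conditions: TBSCl, imidazole, DMF, rt
Reagents that add atoms: tert-butyldimethylsilyl chloride CC(C)(C)[Si](C)(C)Cl
Why: Silyl ether formation installs the bulky directing group without touching the stereocentre.

Step 5
Reactants: 5 (S)-4-[(tert-butyldimethylsilyl)oxy]-2-methylcyclopent-2-en-1-one; 6 isopropenylmagnesium bromide; 7 acetaldehyde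
Product: 9 (2R,3S,4S)-4-[(tert-butyldimethylsilyl)oxy]-2-(1-hydroxyethyl)-2-methyl-3-(prop-1-en-2-yl)cyclopentan-1-one (carbinol epimers), via magnesium enolate 8 (not isolated)
Conditions: 6 (1.5 equiv), CuBr·SMe2 (20 mol %), THF, −78 → −40 °C; then 7 (3 equiv), −78 °C; then H2O
Reagents that add atoms: isopropenylmagnesium bromide C=C(C)[Mg]Br; acetaldehyde CC=O
Why: Tandem copper-catalysed conjugate (Michael-type) addition and intermolecular aldol reaction: isopropenyl adds anti to OTBS, and enolate 8 takes acetaldehyde anti to isopropenyl, so the quaternary carbon carries its C2 chain trans and its methyl cis to isopropenyl.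

Step 6
Reactants: 9 (2R,3S,4S)-4-[(tert-butyldimethylsilyl)oxy]-2-(1-hydroxyethyl)-2-methyl-3-(prop-1-en-2-yl)cyclopentan-1-one
Product: 10 (2R,3S,4S)-4-[(tert-butyldimethylsilyl)oxy]-2-methyl-3-(prop-1-en-2-yl)-2-{1-[(triethylsilyl)oxy]ethyl}cyclopentan-1-one
Conditions: Et3SiOTf, 2,6-lutidine, CH2Cl2, −78 °C
Reagents that add atoms: triethylsilyl triflate CC[Si](CC)(CC)OS(=O)(=O)C(F)(F)F
Why: Silyl ether formation protects the retro-aldol-prone β-hydroxy ketone for the basic steps ahead.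

Step 7
Reactants: 10 (2R,3S,4S)-4-[(tert-butyldimethylsilyl)oxy]-2-methyl-3-(prop-1-en-2-yl)-2-{1-[(triethylsilyl)oxy]ethyl}cyclopentan-1-one
Product: 11 (2R,3S,4S)-4-[(tert-butyldimethylsilyl)oxy]-3-(2-hydroxypropan-2-yl)-2-methyl-2-{1-[(triethylsilyl)oxy]ethyl}cyclopentan-1-one
Conditions: Co(acac)2 (cobalt bis(acetylacetonate), 20 mol %), PhSiH3, O2 (1 atm), i-PrOH/THF, rt
Reagents that add atoms: dioxygen O=O
Why: Mukaiyama hydration (cobalt-hydride hydrogen-atom transfer, O2 trapping) gives the Markovnikov tertiary alcohol from the only alkene present, and no stereocentre is touched.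

Step 8
Reactants: 11 (2R,3S,4S)-4-[(tert-butyldimethylsilyl)oxy]-3-(2-hydroxypropan-2-yl)-2-methyl-2-{1-[(triethylsilyl)oxy]ethyl}cyclopentan-1-one
Product: 12 (4R,5R)-4-(2-hydroxypropan-2-yl)-5-methyl-5-{1-[(triethylsilyl)oxy]ethyl}cyclopent-2-en-1-one
Conditions: DBU, CH2Cl2, rt → 40 °C
Reagents that add atoms: none
Why: E1cB β-elimination of silanolate removes the directing group once it has done its work, without involving the two remaining ring stereocentres.

Step 9
Reactants: 12 (4R,5R)-4-(2-hydroxypropan-2-yl)-5-methyl-5-{1-[(triethylsilyl)oxy]ethyl}cyclopent-2-en-1-one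
Product: 13 (2R,3R)-3-(2-hydroxypropan-2-yl)-2-methyl-2-{1-[(triethylsilyl)oxy]ethyl}cyclopentan-1-one
Conditions: H2 (1 atm), 10% Pd on carbon, EtOAc, rt
Reagents that add atoms: none
Why: Heterogeneous hydrogenation saturates the enone C=C, the only alkene in the molecule, and creates no stereocentre.

Step 10
Reactants: 13 (2R,3R)-3-(2-hydroxypropan-2-yl)-2-methyl-2-{1-[(triethylsilyl)oxy]ethyl}cyclopentan-1-one; 14 1-bromo-3-methylbut-2-ene (prenyl bromide)
Product: 15 (2R,3R)-3-(2-hydroxypropan-2-yl)-2-methyl-5-(3-methylbut-2-en-1-yl)-2-{1-[(triethylsilyl)oxy]ethyl}cyclopentan-1-one (C-5 epimers)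
Conditions: LiN(i-Pr)2 (2.2 equiv), THF, −78 °C; 14 (1.1 equiv), −78 → −30 °C; then H2O
Reagents that add atoms: 1-bromo-3-methylbut-2-ene CC(C)=CCBr
Why: SN2 alkylation of the lithium enolate, which can form only on the CH2 side because the other α-carbon is quaternary; the tertiary alkoxide is a spectator and the new centre is enolised again in step 15.

Step 11
Reactants: 15 (2R,3R)-3-(2-hydroxypropan-2-yl)-2-methyl-5-(3-methylbut-2-en-1-yl)-2-{1-[(triethylsilyl)oxy]ethyl}cyclopentan-1-one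
Product: 16 (2R,3R)-2-(1-hydroxyethyl)-3-(2-hydroxypropan-2-yl)-2-methyl-5-(3-methylbut-2-en-1-yl)cyclopentan-1-one
Conditions: HF·pyridine, pyridine, THF, 0 °C → rt
Reagents that add atoms: none
Why: Fluoride-mediated cleavage of the only silyl ether frees the secondary alcohol.

Step 12
Reactants: 16 (2R,3R)-2-(1-hydroxyethyl)-3-(2-hydroxypropan-2-yl)-2-methyl-5-(3-methylbut-2-en-1-yl)cyclopentan-1-one
Product: 17 (2R,3R)-2-acetyl-3-(2-hydroxypropan-2-yl)-2-methyl-5-(3-methylbut-2-en-1-yl)cyclopentan-1-one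
Conditions: Dess–Martin periodinane, pyridine, CH2Cl2, rt
Reagents that add atoms: none
Why: Dess–Martin oxidation of the secondary alcohol; the tertiary alcohol cannot be oxidised and both carbinol epimers give the same methyl ketone.

Step 13
Reactants: 17 (2R,3R)-2-acetyl-3-(2-hydroxypropan-2-yl)-2-methyl-5-(3-methylbut-2-en-1-yl)cyclopentan-1-one
Product: 18 (2R,3R)-2-acetyl-2-methyl-5-(3-methylbut-2-en-1-yl)-3-{2-[(triethylsilyl)oxy]propan-2-yl}cyclopentan-1-one
Conditions: Et3SiOTf (1.1 equiv), 2,6-lutidine, CH2Cl2, −78 → 0 °C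
Reagents that add atoms: triethylsilyl triflate CC[Si](CC)(CC)OS(=O)(=O)C(F)(F)F
Why: Silylation of the tertiary alcohol, so that no alkoxide can add to the non-enolisable 1,3-diketone (retro-Claisen) during the basic steps 14–17.

Step 14
Reactants: 18 (2R,3R)-2-acetyl-2-methyl-5-(3-methylbut-2-en-1-yl)-3-{2-[(triethylsilyl)oxy]propan-2-yl}cyclopentan-1-one; 19 dimethylmethylideneammonium iodide (CH2=NMe2 iodide)
Product: 20 (2R,3R)-2-[3-(dimethylamino)propanoyl]-2-methyl-5-(3-methylbut-2-en-1-yl)-3-{2-[(triethylsilyl)oxy]propan-2-yl}cyclopentan-1-one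
Conditions: LiN(SiMe3)2 (1.1 equiv), THF, −78 °C; then 19, −78 → 0 °C
Reagents that add atoms: dimethylmethylideneammonium iodide C=[N+](C)C.[I-]
Why: Intermolecular Mannich reaction: the amide base removes an acetyl methyl proton faster than the hindered ring methine, and the kinetic enolate adds to the iminium salt.

Step 15
Reactants: 20 (2R,3R)-2-[3-(dimethylamino)propanoyl]-2-methyl-5-(3-methylbut-2-en-1-yl)-3-{2-[(triethylsilyl)oxy]propan-2-yl}cyclopentan-1-one
Product: 23 (1R,5S,7R)-1-methyl-5-(3-methylbut-2-en-1-yl)-7-{2-[(triethylsilyl)oxy]propan-2-yl}bicyclo[3.2.1]octane-2,8-dione, via ammonium iodide 21 (not isolated), via vinyl ketone 22 (not isolated)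
Conditions: MeI (5 equiv), THF, rt; evaporate; KOt-Bu (1.3 equiv), THF/t-BuOH, −20 → 0 °C
Reagents that add atoms: none
Why: Quaternisation and E1cB (Hofmann-type) elimination release vinyl ketone 22, and intramolecular Michael addition (6-endo) of the ring-ketone enolate closes the six-membered ring; the tether reaches only the face carrying the acyl group, so the prenyl bridgehead is set cis-bridged and the silyloxypropyl group ends exo.

Step 16
Reactants: 23 (1R,5S,7R)-1-methyl-5-(3-methylbut-2-en-1-yl)-7-{2-[(triethylsilyl)oxy]propan-2-yl}bicyclo[3.2.1]octane-2,8-dione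
Product: 25 (1R,5S,7R)-1-methyl-5-(3-methylbut-2-en-1-yl)-7-{2-[(triethylsilyl)oxy]propan-2-yl}bicyclo[3.2.1]oct-3-ene-2,8-dione, via silyl enol ether 24 (not isolated)
Conditions: LiN(SiMe3)2, Me3SiCl, THF, −78 °C; then Pd(OAc)2 (1.1 equiv), MeCN, rt
Reagents that add atoms: none
Why: Saegusa–Ito oxidation: the C-2 ketone can enolise only towards C-3 (the bridging ketone cannot enolise), and Pd(OAc)2 dehydrogenates the silyl enol ether to the enone.

Step 17
Reactants: 25 (1R,5S,7R)-1-methyl-5-(3-methylbut-2-en-1-yl)-7-{2-[(triethylsilyl)oxy]propan-2-yl}bicyclo[3.2.1]oct-3-ene-2,8-dione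
Product: 27 (1R,5S,7R)-4-hydroxy-1-methyl-5-(3-methylbut-2-en-1-yl)-7-{2-[(triethylsilyl)oxy]propan-2-yl}bicyclo[3.2.1]octane-2,8-dione (C-4 configuration not assigned), via pinacol boronate 26 (not isolated)
Conditions: CuCl (10 mol %), DPEphos (10 mol %), NaOt-Bu (10 mol %), B2pin2 (1.2 equiv), t-BuOH (2 equiv), THF, rt; then NaBO3·4H2O, THF/H2O, 0 °C → rt
Reagents that add atoms: sodium perborate [Na+].[O-]OB=O
Why: Copper-catalysed conjugate borylation of the enone followed by stereoretentive C–B oxidation puts oxygen on C-4; the configuration of this carbinol is irrelevant because it is oxidised next.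

Step 18
Reactants: 27 (1R,5S,7R)-4-hydroxy-1-methyl-5-(3-methylbut-2-en-1-yl)-7-{2-[(triethylsilyl)oxy]propan-2-yl}bicyclo[3.2.1]octane-2,8-dione
Product: 28 (1S,5R,6R)-5-methyl-1-(3-methylbut-2-en-1-yl)-6-{2-[(triethylsilyl)oxy]propan-2-yl}bicyclo[3.2.1]octane-2,4,8-trione (enolised 2,4-dione)
Conditions: Dess–Martin periodinane, pyridine, CH2Cl2, rt
Reagents that add atoms: none
Why: Dess–Martin oxidation of the β-hydroxy ketone gives the 1,3-diketone, which rests as its enol.

Step 19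
Reactants: 29 (R)-4-benzyl-1,3-oxazolidin-2-one; 30 butanoyl chloride
Product: 31 (R)-4-benzyl-3-butanoyl-1,3-oxazolidin-2-one
Conditions: n-BuLi, THF, −78 °C; then 30, −78 → 0 °C
Reagents that add atoms: butanoyl chloride CCCC(Cl)=O
Why: N-acylation of the lithiated oxazolidinone attaches the Evans auxiliary.

Step 20
Reactants: 31 (R)-4-benzyl-3-butanoyl-1,3-oxazolidin-2-one; 32 iodomethane
Product: 33 (R)-4-benzyl-3-[(2R)-2-methylbutanoyl]-1,3-oxazolidin-2-one
Conditions: NaN(SiMe3)2, THF, −78 °C; MeI (3 equiv), −78 °C; chromatography to a single diastereomer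
Reagents that add atoms: iodomethane CI
Why: Evans asymmetric alkylation: the chelated Z-enolate is methylated on the face opposite the benzyl group, which with the (R)-auxiliary gives the (2R) centre.

Step 21
Reactants: 33 (R)-4-benzyl-3-[(2R)-2-methylbutanoyl]-1,3-oxazolidin-2-one
Product: 34 (R)-2-methylbutanoic acid
Conditions: LiOH, H2O2, THF/H2O, 0 °C; Na2SO3; then HCl
Reagents that add atoms: hydrogen peroxide OO
Why: Hydroperoxide-mediated imide hydrolysis attacks the exocyclic carbonyl selectively and does not epimerise the α-centre.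

Step 22
Reactants: 28 (1S,5R,6R)-5-methyl-1-(3-methylbut-2-en-1-yl)-6-{2-[(triethylsilyl)oxy]propan-2-yl}bicyclo[3.2.1]octane-2,4,8-trione; 34 (R)-2-methylbutanoic acid
Product: 36 (1R,5R,6R)-4-hydroxy-5-methyl-1-(3-methylbut-2-en-1-yl)-3-[(2R)-2-methylbutanoyl]-6-{2-[(triethylsilyl)oxy]propan-2-yl}bicyclo[3.2.1]oct-3-ene-2,8-dione, via enol ester 35 (not isolated)
Conditions: DCC (1.3 equiv), DMAP (1.3 equiv), CH2Cl2, rt
Reagents that add atoms: (R)-2-methylbutanoic acid CC[C@@H](C)C(=O)O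
Why: Steglich O-acylation of the enol followed by DMAP-mediated 1,3 O-to-C acyl shift (crossed Claisen-type C-acylation) gives the chelated triketone under neutral conditions that leave the acyl α-stereocentre intact.

Step 23
Reactants: 36 (1R,5R,6R)-4-hydroxy-5-methyl-1-(3-methylbut-2-en-1-yl)-3-[(2R)-2-methylbutanoyl]-6-{2-[(triethylsilyl)oxy]propan-2-yl}bicyclo[3.2.1]oct-3-ene-2,8-dione
Product: 37 (1R,5R,6R)-4-hydroxy-6-(2-hydroxypropan-2-yl)-5-methyl-1-(3-methylbut-2-en-1-yl)-3-[(2R)-2-methylbutanoyl]bicyclo[3.2.1]oct-3-ene-2,8-dione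
Conditions: HF·pyridine, THF, 0 °C → rt
Reagents that add atoms: none
Why: Fluoride-mediated silyl ether cleavage under mildly acidic conditions frees the tertiary alcohol without forming an alkoxide next to the bridging ketone.

**Compound list**

1 | 1-(furan-2-yl)ethanol (racemic) | CC(O)c1ccco1 | starting material
2 | rac-trans-4-hydroxy-5-methylcyclopent-2-en-1-one (one enantiomer drawn) | O=C1C=C[C@@H](O)[C@@H]1C | intermediate
3 | rac-4-hydroxy-2-methylcyclopent-2-en-1-one | CC1=CC(O)CC1=O | intermediate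
4 | (S)-4-hydroxy-2-methylcyclopent-2-en-1-one | CC1=C[C@@H](O)CC1=O | intermediate
5 | (S)-4-[(tert-butyldimethylsilyl)oxy]-2-methylcyclopent-2-en-1-one | CC1=C[C@@H](O[Si](C)(C)C(C)(C)C)CC1=O | intermediate
6 | isopropenylmagnesium bromide | C=C(C)[Mg]Br | starting material
7 | acetaldehyde | CC=O | starting material
8 | bromomagnesium (3S,4S)-4-[(tert-butyldimethylsilyl)oxy]-2-methyl-3-(prop-1-en-2-yl)cyclopent-1-en-1-olate | CC1=C(O[Mg]Br)C[C@H](O[Si](C)(C)C(C)(C)C)[C@H]1C(C)=C | intermediate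
9 | (2R,3S,4S)-4-[(tert-butyldimethylsilyl)oxy]-2-(1-hydroxyethyl)-2-methyl-3-(prop-1-en-2-yl)cyclopentan-1-one (carbinol epimers) | CC(O)[C@]1(C)C(=O)C[C@H](O[Si](C)(C)C(C)(C)C)[C@H]1C(C)=C | intermediate
10 | (2R,3S,4S)-4-[(tert-butyldimethylsilyl)oxy]-2-methyl-3-(prop-1-en-2-yl)-2-{1-[(triethylsilyl)oxy]ethyl}cyclopentan-1-one | CC(O[Si](CC)(CC)CC)[C@]1(C)C(=O)C[C@H](O[Si](C)(C)C(C)(C)C)[C@H]1C(C)=C | intermediate
11 | (2R,3S,4S)-4-[(tert-butyldimethylsilyl)oxy]-3-(2-hydroxypropan-2-yl)-2-methyl-2-{1-[(triethylsilyl)oxy]ethyl}cyclopentan-1-one | CC(O[Si](CC)(CC)CC)[C@]1(C)C(=O)C[C@H](O[Si](C)(C)C(C)(C)C)[C@H]1C(C)(C)O | intermediate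
12 | (4R,5R)-4-(2-hydroxypropan-2-yl)-5-methyl-5-{1-[(triethylsilyl)oxy]ethyl}cyclopent-2-en-1-one | CC(O[Si](CC)(CC)CC)[C@]1(C)C(=O)C=C[C@H]1C(C)(C)O | intermediate
13 | (2R,3R)-3-(2-hydroxypropan-2-yl)-2-methyl-2-{1-[(triethylsilyl)oxy]ethyl}cyclopentan-1-one | CC(O[Si](CC)(CC)CC)[C@]1(C)C(=O)CC[C@H]1C(C)(C)O | intermediate
14 | 1-bromo-3-methylbut-2-ene (prenyl bromide) | CC(C)=CCBr | starting material
15 | (2R,3R)-3-(2-hydroxypropan-2-yl)-2-methyl-5-(3-methylbut-2-en-1-yl)-2-{1-[(triethylsilyl)oxy]ethyl}cyclopentan-1-one (C-5 epimers) | CC(O[Si](CC)(CC)CC)[C@]1(C)C(=O)C(CC=C(C)C)C[C@H]1C(C)(C)O | intermediate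
16 | (2R,3R)-2-(1-hydroxyethyl)-3-(2-hydroxypropan-2-yl)-2-methyl-5-(3-methylbut-2-en-1-yl)cyclopentan-1-one | CC(O)[C@]1(C)C(=O)C(CC=C(C)C)C[C@H]1C(C)(C)O | intermediate
17 | (2R,3R)-2-acetyl-3-(2-hydroxypropan-2-yl)-2-methyl-5-(3-methylbut-2-en-1-yl)cyclopentan-1-one | CC(=O)[C@]1(C)C(=O)C(CC=C(C)C)C[C@H]1C(C)(C)O | intermediate
18 | (2R,3R)-2-acetyl-2-methyl-5-(3-methylbut-2-en-1-yl)-3-{2-[(triethylsilyl)oxy]propan-2-yl}cyclopentan-1-one | CC(=O)[C@]1(C)C(=O)C(CC=C(C)C)C[C@H]1C(C)(C)O[Si](CC)(CC)CC | intermediate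
19 | dimethylmethylideneammonium iodide | C=[N+](C)C.[I-] | starting material
20 | (2R,3R)-2-[3-(dimethylamino)propanoyl]-2-methyl-5-(3-methylbut-2-en-1-yl)-3-{2-[(triethylsilyl)oxy]propan-2-yl}cyclopentan-1-one | CN(C)CCC(=O)[C@]1(C)C(=O)C(CC=C(C)C)C[C@H]1C(C)(C)O[Si](CC)(CC)CC | intermediate
21 | N-methyl quaternary ammonium iodide of 20 | C[N+](C)(C)CCC(=O)[C@]1(C)C(=O)C(CC=C(C)C)C[C@H]1C(C)(C)O[Si](CC)(CC)CC.[I-] | intermediate
22 | (2R,3R)-2-methyl-5-(3-methylbut-2-en-1-yl)-2-(prop-2-enoyl)-3-{2-[(triethylsilyl)oxy]propan-2-yl}cyclopentan-1-one | C=CC(=O)[C@]1(C)C(=O)C(CC=C(C)C)C[C@H]1C(C)(C)O[Si](CC)(CC)CC | intermediate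
23 | (1R,5S,7R)-1-methyl-5-(3-methylbut-2-en-1-yl)-7-{2-[(triethylsilyl)oxy]propan-2-yl}bicyclo[3.2.1]octane-2,8-dione | C1C(=O)[C@]2(C)C(=O)[C@@](CC=C(C)C)(C[C@H]2C(C)(C)O[Si](CC)(CC)CC)C1 | intermediate
24 | (1R,5R,7R)-1-methyl-5-(3-methylbut-2-en-1-yl)-7-{2-[(triethylsilyl)oxy]propan-2-yl}-2-[(trimethylsilyl)oxy]bicyclo[3.2.1]oct-2-en-8-one | C1=C(O[Si](C)(C)C)[C@]2(C)C(=O)[C@@](CC=C(C)C)(C[C@H]2C(C)(C)O[Si](CC)(CC)CC)C1 | intermediate
25 | (1R,5S,7R)-1-methyl-5-(3-methylbut-2-en-1-yl)-7-{2-[(triethylsilyl)oxy]propan-2-yl}bicyclo[3.2.1]oct-3-ene-2,8-dione | C1C(=O)[C@]2(C)C(=O)[C@@](CC=C(C)C)(C[C@H]2C(C)(C)O[Si](CC)(CC)CC)C=1 | intermediate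
26 | (1R,5S,7R)-1-methyl-5-(3-methylbut-2-en-1-yl)-4-(4,4,5,5-tetramethyl-1,3,2-dioxaborolan-2-yl)-7-{2-[(triethylsilyl)oxy]propan-2-yl}bicyclo[3.2.1]octane-2,8-dione | C1C(=O)[C@]2(C)C(=O)[C@@](CC=C(C)C)(C[C@H]2C(C)(C)O[Si](CC)(CC)CC)C1B3OC(C)(C)C(C)(C)O3 | intermediate
27 | (1R,5S,7R)-4-hydroxy-1-methyl-5-(3-methylbut-2-en-1-yl)-7-{2-[(triethylsilyl)oxy]propan-2-yl}bicyclo[3.2.1]octane-2,8-dione | C1C(=O)[C@]2(C)C(=O)[C@@](CC=C(C)C)(C[C@H]2C(C)(C)O[Si](CC)(CC)CC)C1O | intermediate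
28 | (1S,5R,6R)-5-methyl-1-(3-methylbut-2-en-1-yl)-6-{2-[(triethylsilyl)oxy]propan-2-yl}bicyclo[3.2.1]octane-2,4,8-trione | C1C(=O)[C@]2(C)C(=O)[C@@](CC=C(C)C)(C[C@H]2C(C)(C)O[Si](CC)(CC)CC)C1=O | intermediate
29 | (R)-4-benzyl-1,3-oxazolidin-2-one | O=C1N[C@H](Cc2ccccc2)CO1 | starting material
30 | butanoyl chloride | CCCC(Cl)=O | starting material
31 | (R)-4-benzyl-3-butanoyl-1,3-oxazolidin-2-one | CCCC(=O)N1[C@H](Cc2ccccc2)COC1=O | intermediate
32 | iodomethane | CI | starting material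
33 | (R)-4-benzyl-3-[(2R)-2-methylbutanoyl]-1,3-oxazolidin-2-one | CC[C@@H](C)C(=O)N1[C@H](Cc2ccccc2)COC1=O | intermediate
34 | (R)-2-methylbutanoic acid | CC[C@@H](C)C(=O)O | intermediate
35 | enol (2R)-2-methylbutanoate of 28 (acyl on the enol oxygen next to the methyl-bearing bridgehead) | C1=C(OC(=O)[C@H](C)CC)[C@]2(C)C(=O)[C@@](CC=C(C)C)(C[C@H]2C(C)(C)O[Si](CC)(CC)CC)C1=O | intermediate
36 | (1R,5R,6R)-4-hydroxy-5-methyl-1-(3-methylbut-2-en-1-yl)-3-[(2R)-2-methylbutanoyl]-6-{2-[(triethylsilyl)oxy]propan-2-yl}bicyclo[3.2.1]oct-3-ene-2,8-dione | CC[C@@H](C)C(=O)C1=C(O)[C@]2(C)C(=O)[C@@](CC=C(C)C)(C[C@H]2C(C)(C)O[Si](CC)(CC)CC)C1=O | intermediate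
37 | (1R,5R,6R)-4-hydroxy-6-(2-hydroxypropan-2-yl)-5-methyl-1-(3-methylbut-2-en-1-yl)-3-[(2R)-2-methylbutanoyl]bicyclo[3.2.1]oct-3-ene-2,8-dione | CC[C@@H](C)C(=O)C1=C(O)[C@]2(C)C(=O)[C@@](CC=C(C)C)(C[C@H]2C(C)(C)O)C1=O | target

**Step count and risks**

Total steps: 23 (20 in the main line, 3 for the acid 34). Longest linear sequence: 20 steps (1–18, 22, 23).

Most likely to fail, step 15 (Michael closure that builds the bridged ring and a quaternary bridgehead; the vinyl ketone may polymerise or the enolate may not close). Fallback: set out from 18 and close the ring at the carboxyl oxidation level instead. LiN(SiMe3)2, CS2 and then MeI turn the methyl ketone into the α-oxo ketene dithioacetal F1. KN(SiMe3)2 then forms the ring-ketone enolate, which adds to the bis(methylsulfanyl) carbon and expels methanethiolate to give the bicyclic β-(methylsulfanyl) enone F2. Aqueous LiOH in THF hydrolyses this vinylogous thioester by addition–elimination, and the route is rejoined at 28, so steps 14–18 are bypassed.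

Second, step 17 (borylation at a β-carbon next to a quaternary bridgehead, with alkoxide present beside a cleavable 1,3-diketone). Fallback: set out from 25 and use nucleophilic epoxidation with t-BuOOH and DBU to give the epoxy ketone F3. Pd(PPh3)4 with dppe in hot toluene then isomerises the α,β-epoxy ketone to the 1,3-diketone, which rejoins the route at 28.

Third, step 22 (the O-to-C acyl shift may stall at the enol ester on this hindered dione, or the acyl α-centre may erode). Fallback: set out from 28 and methylate the enol with Me3SiCHN2 to the methyl enol ether F4 (either regioisomer serves). Lithium 2,2,6,6-tetramethylpiperidide at −78 °C lithiates the vinyl CH between the two oxygenated carbons, and the anion is acylated with (R)-2-methylbutanoyl chloride F5 (from 34 and oxalyl chloride) to give the acylated methyl enol ether F6. LiOH in aqueous dioxane cleaves the enol ether and the route is rejoined at 36.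

**Further compounds**

F1 | step 15 | (2S,3R)-2-[3,3-bis(methylsulfanyl)prop-2-enoyl]-2-methyl-5-(3-methylbut-2-en-1-yl)-3-{2-[(triethylsilyl)oxy]propan-2-yl}cyclopentan-1-one | CSC(SC)=CC(=O)[C@]1(C)C(=O)C(CC=C(C)C)C[C@H]1C(C)(C)O[Si](CC)(CC)CC
F2 | step 15 | (1R,5R,7R)-1-methyl-4-(methylsulfanyl)-5-(3-methylbut-2-en-1-yl)-7-{2-[(triethylsilyl)oxy]propan-2-yl}bicyclo[3.2.1]oct-3-ene-2,8-dione | C1C(=O)[C@]2(C)C(=O)[C@@](CC=C(C)C)(C[C@H]2C(C)(C)O[Si](CC)(CC)CC)C=1SC
F3 | step 17 | 3,4-epoxide of enone 25 (oxirane on C-3/C-4, other centres as in 25) | C13C(=O)[C@]2(C)C(=O)[C@@](CC=C(C)C)(C[C@H]2C(C)(C)O[Si](CC)(CC)CC)C1O3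
F4 | step 22 | 4-methoxy-5-methyl-1-(3-methylbut-2-en-1-yl)-6-{2-[(triethylsilyl)oxy]propan-2-yl}bicyclo[3.2.1]oct-3-ene-2,8-dione (ring centres as in 28) | C1=C(OC)[C@]2(C)C(=O)[C@@](CC=C(C)C)(C[C@H]2C(C)(C)O[Si](CC)(CC)CC)C1=O
F5 | step 22 | (R)-2-methylbutanoyl chloride | CC[C@@H](C)C(Cl)=O
F6 | step 22 | 4-methoxy-5-methyl-1-(3-methylbut-2-en-1-yl)-3-[(2R)-2-methylbutanoyl]-6-{2-[(triethylsilyl)oxy]propan-2-yl}bicyclo[3.2.1]oct-3-ene-2,8-dione (ring centres as in 36) | CC[C@@H](C)C(=O)C1=C(OC)[C@]2(C)C(=O)[C@@](CC=C(C)C)(C[C@H]2C(C)(C)O[Si](CC)(CC)CC)C1=O
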